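**Retrosynthetic overview**

1. Numbering: C1 hemiketal carbon, C2 CHOH, C3 ketone, C4 tertiary carbinol, C5=C6 alkene, C7 enone carbonyl, C8 CMe2, C9 CHMe, C10 ring-fusion CH, C11 CH2; ring A pyranone (primed locants), ring B dihydropyran, ring C seven-membered, ring D cyclopentenone. The strategy rests on ring C: C1 and C3 are both at the carbonyl oxidation level and 1,3-related through C2, and C4 is quaternary, so C1–C2 can be inserted as a ketene into the C3–C10 bond of a diquinane (ring D fused to the five-membered ring C3–C4–C5–C9–C10).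
2. Ring B (last): C10–C11 and O–C1 by hetero-Diels–Alder addition of the 3-methylidene-pyran-2,4-dione from the ring A pyranone to the C1=C10 enol ether of the bis-silylated ring C dione; C2–O by Rubottom oxidation of the C2=C3 enol ether that remains; hemiketal on desilylation.
3. Ring C: dichloroketene [2+2] on the C3=C10 silyl enol ether (C1–C10, C2–C3), dechlorination, then retro-aldol cleavage of C3–C10 (two-carbon ring enlargement).
4. Diquinane: C3–C4 by carbene-catalysed crossed benzoin of an ene-dione aldehyde (sets C4); C5–C9 by organocatalytic Mukaiyama–Michael addition of the enol silane of 2,2-dimethylcyclopentane-1,3-dione to crotonaldehyde (sets C9).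
5. Order of ring formation: ring D (bought) → five-membered carbocycle → ring C → ring B onto bought ring A.

Key step: step 8

Assumption: ring–chain tautomerism of the hemiketal exposes a 2-hydroxy-1,3-diketone, so C1, C2 and C10 of the target can equilibrate; the target is taken to be the thermodynamically preferred hemiketal (rings B/C trans-fused, axial C1 hydroxyl), and only C4 and C9 have to be built irreversibly.

**Route**

Step 1
Reactants: 1 2,2-dimethylcyclopentane-1,3-dione
Product: 2 2,2-dimethyl-3-(trimethylsilyloxy)cyclopent-3-en-1-one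
Conditions: LiN(i-Pr)2 (1.05 equiv), THF, −78 °C; TMSCl, −78 °C → rt
Reagents that add atoms: chlorotrimethylsilane, C[Si](C)(C)Cl
Why: Kinetic enolate formation and O-silylation; C8 is quaternary and the two α-methylenes are equivalent, so only one mono enol silane can form.

Step 2
Reactants: 2 2,2-dimethyl-3-(trimethylsilyloxy)cyclopent-3-en-1-one; 3 (E)-but-2-enal (crotonaldehyde)
Product: 5 4-[(2R)-4,4-dimethoxybutan-2-yl]-2,2-dimethylcyclopentane-1,3-dione, via aldehyde 4 (not isolated)
Conditions: (2S,5S)-5-benzyl-2-tert-butyl-3-methylimidazolidin-4-one trifluoroacetate (20 mol%), t-BuOH–i-PrOH, −20 °C; then HC(OMe)3, MeOH, TsOH (cat.), rt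
Reagents that add atoms: trimethyl orthoformate, COC(OC)OC; methanol, CO
Why: Iminium-catalysed Mukaiyama–Michael addition, in which the enol silane attacks the β-carbon of the crotonaldehyde iminium ion on the face left open by the benzyl group and should set C9 as R (the mirror-image catalyst is used if the sense proves opposite); the ring carbon C5 forms as a mixture that step 3 erases, and the aldehyde is masked in the same flask as its dimethyl acetal.

Step 3
Reactants: 5 4-[(2R)-4,4-dimethoxybutan-2-yl]-2,2-dimethylcyclopentane-1,3-dione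
Product: 7 4-[(2R)-4,4-dimethoxybutan-2-yl]-2,2-dimethylcyclopent-4-ene-1,3-dione, via enol silane 6 (not isolated)
Conditions: LiN(i-Pr)2, TMSCl, THF, −78 °C; then Pd(OAc)2 (1.05 equiv), MeCN, rt
Reagents that add atoms: none
Why: Saegusa–Ito dehydrogenation, in which kinetic enolisation at the C6 methylene, palladation of the enol silane and β-hydride loss of H-5 give the conjugated ene-dione, so that C5 becomes sp2 and only C9 remains stereogenic.

Step 4
Reactants: 7 4-[(2R)-4,4-dimethoxybutan-2-yl]-2,2-dimethylcyclopent-4-ene-1,3-dione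
Product: 8 (3R)-3-(4,4-dimethyl-3,5-dioxocyclopent-1-en-1-yl)butanal
Conditions: 1 M HCl, THF, rt
Reagents that add atoms: water, O
Why: Acid hydrolysis of the dimethyl acetal; the ene-dione is stable to dilute acid and no base touches the γ-hydrogen at C9.

Step 5
Reactants: 8 (3R)-3-(4,4-dimethyl-3,5-dioxocyclopent-1-en-1-yl)butanal
Product: 9 (3R,6aR)-6a-hydroxy-3,6,6-trimethyl-2,3,6,6a-tetrahydropentalene-1,5-dione (diquinane ketol: C3 ketone, C4 hydroxyl anti to the C9 methyl, ring D enone)
Conditions: cis-2-mesityl-5a,10b-dihydro-4H,6H-indeno[2,1-b][1,2,4]triazolo[4,3-d][1,4]oxazin-2-ium chloride (15 mol%; the matched antipode, which gives 4R), i-Pr2NEt (15 mol%), toluene, rt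
Reagents that add atoms: none
Why: Intramolecular crossed benzoin reaction, in which the Breslow intermediate of the aldehyde adds to the C4 ketone in a 5-exo closure (Stetter addition at C6 would be 5-endo and the C7 carbonyl is out of reach) to form C3–C4, the C3 ketone and the C4 carbinol; the chiral carbene, matched with C9, should place the hydroxyl anti to the C9 methyl (4R).

Step 6
Reactants: 9 diquinane ketol
Product: 10 (3R,6aR)-6a-(tert-butyldimethylsilyloxy)-3,6,6-trimethyl-2,3,6,6a-tetrahydropentalene-1,5-dione (C4 TBS ether of 9)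
Conditions: TBSOTf, 2,6-lutidine, CH2Cl2, 0 °C → rt
Reagents that add atoms: tert-butyldimethylsilyl trifluoromethanesulfonate, CC(C)(C)[Si](C)(C)OS(=O)(=O)C(F)(F)F
Why: Silyl triflate silylation of the hindered tertiary α-hydroxy ketone; 2,6-lutidine is too weak a base to enolise either ketone.

Step 7
Reactants: 10 C4 TBS ether of 9
Product: 11 diquinane silyl enol ether (10 with C3 as its trimethylsilyl enol ether, C3=C10; C4 R OTBS, C9 R methyl, ring D enone)
Conditions: LiN(i-Pr)2 (1.05 equiv), TMSCl (in situ), THF, −78 °C; Et3N, pentane work-up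
Reagents that add atoms: chlorotrimethylsilane, C[Si](C)(C)Cl
Why: Kinetic deprotonation with internal silyl quench; C3 can enolise only towards C10 because C4 is quaternary, and removal of the secondary α-hydrogen at C10 should be much faster than removal of the tertiary γ-hydrogen at C9 of the ring D enone.

Step 8
Reactants: 11 diquinane silyl enol ether; 12 trichloroacetyl chloride
Product: 16 ring C 1,3-dione (seven-membered ring C1(=O)–C2H2–C3(=O)–C4(OTBS)–C5–C9(Me)–C10H2 fused at C4–C5 to the ring D enone; 4R,9R in the numbering used here), via dichloroketene 13 (not isolated), via dichlorocyclobutanone 14 (not isolated), via siloxycyclobutanone 15 (not isolated)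
Conditions: 12, Zn–Cu couple, Et2O–DME, 0 °C → rt; filter; Zn, AcOH, i-PrOH–H2O, 0 °C; filter; 40 °C
Reagents that add atoms: trichloroacetyl chloride (12), ClC(Cl)(Cl)C(Cl)=O
Why: Zinc dehalogenation of 12 gives dichloroketene 13, whose electrophilic carbonyl carbon (C1) bonds to the nucleophilic enol ether carbon C10 while its CCl2 carbon (C2) closes onto the siloxy carbon C3, an asynchronous [2+2] cycloaddition that is the known reaction of dichloroketene with cyclopentanone silyl enol ethers. The four-membered ring is closed by this cycloaddition, suprafacially on the enol ether and therefore cis-fused, most likely on the face away from the C4 silyl ether; ring C is not closed by a new bond but arises when the ring-fusion bond C3–C10 of the bicyclo[3.2.0] unit is broken. Both chlorine atoms are removed with Zn/AcOH at the cyclobutanone stage (15), because a β-alkoxide next to a CCl2 group would expel the dichloroenolate and cut C2–C3, which gives a C10 dichloroacetyl ketone and no ring enlargement. Mild aqueous acid then removes the trimethylsilyl group of 15 and the strained β-hydroxy cyclobutanone undergoes retro-aldol cleavage of C3–C10, which leaves C1 and C3 as a 1,3-dione with C2 between them in a seven-membered ring. No stereocentre that survives is created (C3 and C10 of 14 and 15 are lost again) and C4 and C9 are not touched. The step needs regioselectivity, secured by the polarity of the enol ether and the single enolisation site of C3, and chemoselectivity, secured because the electron-poor ring D enone does not react with an electrophilic ketene and the tertiary TBS ether survives the aqueous acetic acid that cleaves the trimethylsilyl ether.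

Step 9
Reactants: 16 ring C 1,3-dione
Product: 17 1,3-bis(trimethylsilyloxy)-1,3-diene of 16 (C10=C1(OTMS)–C2=C3(OTMS); C4 OTBS, ring D enone)
Conditions: TMSOTf (2.3 equiv), Et3N (3 equiv), Et2O, 0 °C → rt; pentane extraction
Reagents that add atoms: trimethylsilyl trifluoromethanesulfonate, C[Si](C)(C)OS(=O)(=O)C(F)(F)F
Why: Soft enolisation turns the 1,3-dione into its bis(silyloxy)diene, a neutral equivalent of the dione dianion whose terminal carbon is C10 (C4 blocks the other side); amide bases are avoided because they would remove the γ-hydrogen at C9 of the ring D enone before deprotonating the dione monoanion a second time.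

Step 10
Reactants: 18 4-hydroxy-5,6-dimethyl-2H-pyran-2-one
Product: 19 3-[(dimethylamino)methyl]-4-hydroxy-5,6-dimethyl-2H-pyran-2-one
Conditions: CH2(NMe2)2, CH2Cl2, rt
Reagents that add atoms: bis(dimethylamino)methane, CN(C)CN(C)C
Why: Mannich aminomethylation at the nucleophilic C3' of the 4-hydroxypyranone by the iminium ion released from the aminal.

Step 11
Reactants: 17 bis(trimethylsilyloxy)diene; 19 3-[(dimethylamino)methyl]-4-hydroxy-5,6-dimethyl-2H-pyran-2-one
Product: 21 hetero-Diels–Alder adduct (rings A to D complete; C1 trimethylsilyl ketal with ring B cis-fused, C2=C3(OTMS) enol ether, C4 OTBS), via methylidenepyrandione 20 (not isolated)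
Conditions: 19 (1.5 equiv), 1,4-dioxane, 95 °C, N2 sweep
Reagents that add atoms: none
Why: Heating releases dimethylamine from 19 to give the 1-oxadiene 20, which should add across the terminal C10=C1 enol ether of 17 in an inverse-electron-demand hetero-Diels–Alder reaction (or its stepwise Mukaiyama–Michael/ketalisation equivalent), forming C11–C10 and O–C1 and so ring B; C10 is set by approach of 20 anti to the neighbouring C9 methyl, while the cis C1 configuration and any γ-pyrone regioisomer are re-set through the hemiketal equilibrium in step 13.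

Step 12
Reactants: 21 hetero-Diels–Alder adduct
Product: 22 C2 trimethylsilyloxy C3 ketone (21 with C2–OTMS and C3=O in place of the enol ether)
Conditions: DMDO (1.1 equiv), acetone–CH2Cl2, −40 °C
Reagents that add atoms: dimethyldioxirane, CC1(C)OO1
Why: Rubottom oxidation, in which the electron-rich C2=C3 silyl enol ether takes up oxygen in preference to the enone and pyranone double bonds and silyl migration gives the α-silyloxy ketone, oxygen being expected on the face of C2 anti to the bulky C4 silyl ether (2R).

Step 13
Reactants: 22 C2 trimethylsilyloxy C3 ketone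
Product: 23 CNP0525404.1 (1S,2R,4R,9R,10R in the numbering used here)
Conditions: HF·pyridine, THF, 0 °C → rt; aq. NaHCO3; then CHCl3 (trace AcOH), rt
Reagents that add atoms: none
Why: Fluoride cleaves the two trimethylsilyl ethers and the tertiary TBS ether, and the freed C1 hemiketal equilibrates through its open hydroxypyranone–ketone form to trans-fused ring B with an axial (anomeric) C1 hydroxyl, the arrangement of the target; C2 and C10, epimerisable in the open form, are expected to hold or settle in the target configuration.

**Compound list**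

1 | 2,2-dimethylcyclopentane-1,3-dione | CC1(C)C(=O)CCC1=O | starting material
2 | 2,2-dimethyl-3-(trimethylsilyloxy)cyclopent-3-en-1-one | CC1(C)C(=O)CC=C1O[Si](C)(C)C | intermediate
3 | (E)-but-2-enal (crotonaldehyde) | C/C=C/C=O | starting material
4 | (3R)-3-(3,3-dimethyl-2,4-dioxocyclopentyl)butanal (both epimers at ring carbon C5) | CC1(C)C(=O)CC([C@H](C)CC=O)C1=O | intermediate (not isolated)
5 | 4-[(2R)-4,4-dimethoxybutan-2-yl]-2,2-dimethylcyclopentane-1,3-dione (both epimers at C5) | CC1(C)C(=O)CC([C@H](C)CC(OC)OC)C1=O | intermediate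
6 | 5-[(2R)-4,4-dimethoxybutan-2-yl]-2,2-dimethyl-3-(trimethylsilyloxy)cyclopent-3-en-1-one | CC1(C)C(=O)C([C@H](C)CC(OC)OC)C=C1O[Si](C)(C)C | intermediate (not isolated)
7 | 4-[(2R)-4,4-dimethoxybutan-2-yl]-2,2-dimethylcyclopent-4-ene-1,3-dione | CC1(C)C(=O)C=C([C@H](C)CC(OC)OC)C1=O | intermediate
8 | (3R)-3-(4,4-dimethyl-3,5-dioxocyclopent-1-en-1-yl)butanal | CC1(C)C(=O)C=C([C@H](C)CC=O)C1=O | intermediate
9 | (3R,6aR)-6a-hydroxy-3,6,6-trimethyl-2,3,6,6a-tetrahydropentalene-1,5-dione | O=C1C[C@@H](C)C2=CC(=O)C(C)(C)[C@@]12O | intermediate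
10 | (3R,6aR)-6a-(tert-butyldimethylsilyloxy)-3,6,6-trimethyl-2,3,6,6a-tetrahydropentalene-1,5-dione | O=C1C[C@@H](C)C2=CC(=O)C(C)(C)[C@@]12O[Si](C)(C)C(C)(C)C | intermediate
11 | diquinane silyl enol ether: C3=C10 trimethylsilyl enol ether of 10 | C[Si](C)(C)OC1=C[C@@H](C)C2=CC(=O)C(C)(C)[C@@]12O[Si](C)(C)C(C)(C)C | intermediate (key-step precursor)
12 | trichloroacetyl chloride | ClC(Cl)(Cl)C(Cl)=O | starting material
13 | dichloroketene | ClC(Cl)=C=O | intermediate (not isolated)
14 | 2,2-dichloro-3-(trimethylsilyloxy)cyclobutanone cis-fused across C3–C10 (C1 carbonyl on C10, C2 = CCl2 on C3; C4 and C9 as in 11; C3 and C10 unassigned, lost later) | C[Si](C)(C)OC12C(Cl)(Cl)C(=O)C1[C@@H](C)C1=CC(=O)C(C)(C)[C@@]21O[Si](C)(C)C(C)(C)C | intermediate (not isolated)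
15 | 3-(trimethylsilyloxy)cyclobutanone cis-fused across C3–C10 (14 with C2 = CH2) | C[Si](C)(C)OC12CC(=O)C1[C@@H](C)C1=CC(=O)C(C)(C)[C@@]21O[Si](C)(C)C(C)(C)C | intermediate (not isolated)
16 | ring C 1,3-dione with C4 OTBS and ring D enone (4R,9R) | O=C1C[C@@H](C)C2=CC(=O)C(C)(C)[C@@]2(O[Si](C)(C)C(C)(C)C)C(=O)C1 | intermediate (key-step product)
17 | bis(trimethylsilyloxy)diene of 16, C10=C1(OTMS)–C2=C3(OTMS) | C[Si](C)(C)OC1=C[C@@H](C)C2=CC(=O)C(C)(C)[C@@]2(O[Si](C)(C)C(C)(C)C)C(O[Si](C)(C)C)=C1 | intermediate
18 | 4-hydroxy-5,6-dimethyl-2H-pyran-2-one | Cc1oc(=O)cc(O)c1C | starting material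
19 | 3-[(dimethylamino)methyl]-4-hydroxy-5,6-dimethyl-2H-pyran-2-one | Cc1oc(=O)c(CN(C)C)c(O)c1C | intermediate
20 | 5,6-dimethyl-3-methylidene-2H-pyran-2,4(3H)-dione | C=C1C(=O)OC(C)=C(C)C1=O | intermediate (not isolated)
21 | tetracyclic adduct: C1 trimethylsilyl ketal (ring B cis-fused), C2=C3(OTMS), C4 OTBS, C11 on C10 anti to the C9 methyl | Cc1oc(=O)c2c(c1C)O[C@@]1(O[Si](C)(C)C)C=C(O[Si](C)(C)C)[C@@]3(O[Si](C)(C)C(C)(C)C)C(=CC(=O)C3(C)C)[C@H](C)[C@H]1C2 | intermediate
22 | tetracycle with C1 trimethylsilyl ketal, C2 OTMS, C3 ketone, C4 OTBS | Cc1oc(=O)c2c(c1C)O[C@@]1(O[Si](C)(C)C)[C@H](O[Si](C)(C)C)C(=O)[C@@]3(O[Si](C)(C)C(C)(C)C)C(=CC(=O)C3(C)C)[C@H](C)[C@H]1C2 | intermediate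
23 | CNP0525404.1 | Cc1oc(=O)c2c(c1C)O[C@]1(O)[C@H](O)C(=O)[C@@]3(O)C(=CC(=O)C3(C)C)[C@H](C)[C@H]1C2 | target

**Step count**

Total: 13 steps. Longest linear sequence: 12 steps (steps 1–9 and 11–13); step 10 is a one-step side branch.

**Steps most likely to fail**

1. Step 8. The ketene may fail to close the four-membered ring at the congested C3, so that silyl transfer leads to C-acylation at C10, or the cyclobutanone may open across C2–C3 instead of C3–C10. Fallback, setting out from 9 and returning at 16: the bulky silyl group is introduced only after ring enlargement, so the substrate and the order of events change. Ketol 9 is doubly silylated (LiN(i-Pr)2, 2.2 equiv, TMSCl, THF, −78 °C) to the bis(trimethylsilyl) derivative F1, in which C4 carries only a trimethylsilyl ether next to the C3=C10 enol ether. Cycloaddition with dichloroketene 13 gives dichlorocyclobutanone F2, and Zn/AcOH gives cyclobutanone F3. Warming in aqueous acetic acid removes both trimethylsilyl groups and opens the ring to the C4-hydroxy dione F4. TBSOTf/2,6-lutidine with aqueous work-up, which hydrolyses any enol silyl ether, then gives 16.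

2. Step 11. Dimerisation of the oxadiene or protodesilylation of the diene by the acidic Mannich base may outrun the cycloaddition, and attack at C2 instead of C10 is possible. Fallback, setting out from 17 and returning at 23: ring B is built by Mannich and Michael chemistry instead of cycloaddition. Mukaiyama–Mannich reaction of 17 with CH2=NMe2+ I− (CH2Cl2, rt, aqueous work-up) gives the C10 aminomethyl dione F5. Heating F5 with pyranone 18 (dioxane, 90 °C) expels dimethylamine to give the C10 methylidene dione F6, to which C3' of 18 adds in a Michael reaction, and the adduct closes to the hemiketal F7. DMDO hydroxylates the enol form of F7 at C2 to give the C4 TBS ether of the target F8, and HF·pyridine gives 23.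

3. Step 5. Conjugate addition of the carbene to the ene-dione may consume the catalyst, facial selectivity at C4 may be poor, and base may erode C9 through the γ-position. Fallback, setting out from 5 and returning at 9: the ring is closed reductively before the ene-dione exists. Acetal 5 is hydrolysed to aldehyde 4, and SmI2 (THF, t-BuOH, −78 °C) closes C3–C4 by ketyl–carbonyl pinacol coupling to the cis-diol F9; only the C5 epimer that places the C9 methyl on the concave face is carried on, the other being separated. The diol is protected as acetonide F10 (2,2-dimethoxypropane, TsOH cat.). IBX (DMSO, 70 °C) dehydrogenates the C7 ketone, which can enolise only towards C6, to give enone acetonide F11. Aqueous acid gives enone diol F12, and Parikh–Doering oxidation (SO3·pyridine, DMSO, Et3N) of the secondary C3 alcohol gives 9.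

**Further compounds**

F1 | step 8 | bis(trimethylsilyl) derivative of 9 (C4 OTMS, C3=C10 trimethylsilyl enol ether) | C[Si](C)(C)OC1=C[C@@H](C)C2=CC(=O)C(C)(C)[C@@]12O[Si](C)(C)C
F2 | step 8 | dichlorocyclobutanone from F1 (C4 OTMS analogue of 14) | C[Si](C)(C)OC12C(Cl)(Cl)C(=O)C1[C@@H](C)C1=CC(=O)C(C)(C)[C@@]21O[Si](C)(C)C
F3 | step 8 | dechlorinated cyclobutanone (C4 OTMS analogue of 15) | C[Si](C)(C)OC12CC(=O)C1[C@@H](C)C1=CC(=O)C(C)(C)[C@@]21O[Si](C)(C)C
F4 | step 8 | ring C 1,3-dione with free C4 hydroxyl | O=C1C[C@@H](C)C2=CC(=O)C(C)(C)[C@@]2(O)C(=O)C1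
F5 | step 11 | C10 (dimethylamino)methyl derivative of dione 16 (C10 unassigned) | CN(C)CC1C(=O)CC(=O)[C@@]2(O[Si](C)(C)C(C)(C)C)C(=CC(=O)C2(C)C)[C@@H]1C
F6 | step 11 | C10 methylidene derivative of dione 16 | C=C1C(=O)CC(=O)[C@@]2(O[Si](C)(C)C(C)(C)C)C(=CC(=O)C2(C)C)[C@@H]1C
F7 | step 11 | 2-deoxy hemiketal with C4 OTBS (rings A to D, C2 = CH2) | Cc1oc(=O)c2c(c1C)O[C@]1(O)CC(=O)[C@@]3(O[Si](C)(C)C(C)(C)C)C(=CC(=O)C3(C)C)[C@H](C)[C@H]1C2
F8 | step 11 | C4 TBS ether of the target | Cc1oc(=O)c2c(c1C)O[C@]1(O)[C@H](O)C(=O)[C@@]3(O[Si](C)(C)C(C)(C)C)C(=CC(=O)C3(C)C)[C@H](C)[C@H]1C2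
F9 | step 5 | cis-fused diquinane cis-diol (C3 and C4 hydroxyls, saturated ring D ketone) | O[C@@H]1C[C@@H](C)[C@H]2CC(=O)C(C)(C)[C@@]12O
F10 | step 5 | acetonide of F9 | CC1(C)O[C@@H]2C[C@@H](C)[C@H]3CC(=O)C(C)(C)[C@@]23O1
F11 | step 5 | enone acetonide (C5=C6) | CC1(C)O[C@@H]2C[C@@H](C)C3=CC(=O)C(C)(C)[C@@]23O1
F12 | step 5 | enone diol | O[C@@H]1C[C@@H](C)C2=CC(=O)C(C)(C)[C@@]12O
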